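**Plan**
- Cuts, last to first: C14=C15 and C12=C13 (two Wittig olefinations), the C1 acetate, C4–C18 and C4–C19 (methylation and one-carbon homologation at a C4 ketone), C8=C17 (ketone methylenation), and centrally C5–C6 plus C9–C10 (ring B by a quinone Diels–Alder reaction).
- Enabling feature: quaternary C10 bears the methyl and is bonded to C1, C5 and C9. C5=C10 can therefore be the methyl-bearing double bond of a benzoquinone whose carbonyls become C1 and C4, and sp2 C8 next to C9 can come from the silyloxy carbon of a diene C6=C7–C8(OSi)=C9.
- Forward order: ring A is bought as an arene and oxidised to the quinone; step 5 closes ring B; the C11–C12 arm (a methyl ester) is later tied to O1 as a δ-lactone, a temporary third ring that is reopened at the end to attach C13–C16.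
- Stereochemistry: C10 from the chiral Lewis acid in the cycloaddition; C5 by base equilibration to the trans-decalin; C1 by hydride attack anti to the axial C10 methyl; C9 by equilibration funnelled through the all-chair lactone; C4 by equatorial methylation of an exocyclic enolate; C12=C13 (E) from a stabilised ylide.

Key step: step 5

Conventions: atoms carry the labdane numbers of the target (ring A = C1–C5, C10; ring B = C5–C10; C11, C12 = arm on C9; C17 = exocyclic methylene carbon; C19 = ester carbon on C4). With ring A drawn on the left, C1 upper left and C10 at the top of the ring fusion, α means away from the viewer; the C10 methyl is α in every bicyclic compound (the mirror image of the usual labdane drawing). The target is then 1α-OAc, 4α-CO2Me/4β-CH3, 5β-H, 9α-side chain, 10α-CH3, i.e. (1S,4R,5S,9R,10S).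

Assumption: the oxazaborolidinium ion made from (R)-α,α-diphenylprolinol is taken to shield the face of C5=C10 that would lead to the mirror-image adduct, so that it gives (5R,9R,10S)-8; if the sense of induction is the opposite, the catalyst from (S)-diphenylprolinol is used and nothing else changes.

**Route**

Step 1
Reactants: 1 2-methoxy-6-methylphenol
Product: 2 2-methoxy-6-methyl-1,4-benzoquinone
Conditions: O2 (1 atm), Co(salen) [Co(C16H14N2O2)] (10 mol %), DMF, rt
Reagents that add atoms: dioxygen, O=O
Why: Aerobic para-oxidation of a 2,6-disubstituted phenol with a free para position by the cobalt–salen/O2 system is a standard quinone synthesis, and no stereocentre is involved.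

Step 2
Reactants: 3 methyl 4-chloro-4-oxobutanoate
Product: 4 methyl 4-[methoxy(methyl)amino]-4-oxobutanoate
Conditions: MeNH(OMe)·HCl (1.1 equiv), pyridine (2.2 equiv), CH2Cl2, 0 °C → rt
Reagents that add atoms: N,O-dimethylhydroxylamine hydrochloride, CNOC.Cl
Why: Acylation of N,O-dimethylhydroxylamine by the acid chloride (Weinreb amide formation) is much faster than any reaction at the methyl ester, and no stereocentre is formed.

Step 3
Reactants: 4 methyl 4-[methoxy(methyl)amino]-4-oxobutanoate; 5 vinylmagnesium bromide (CH2=CHMgBr)
Product: 6 methyl 4-oxohex-5-enoate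
Conditions: THF, −78 → −20 °C; poured into cold 1 M HCl
Reagents that add atoms: none
Why: Weinreb ketone synthesis, in which the chelated tetrahedral magnesium adduct survives until the acidic quench so that one vinyl group is added and the less electrophilic methyl ester is left alone, while quenching into acid keeps the liberated amine from adding to the new enone.

Step 4
Reactants: 6 methyl 4-oxohex-5-enoate
Product: 7 methyl (3Z)-4-[(triisopropylsilyl)oxy]hexa-3,5-dienoate
Conditions: i-Pr3SiOTf (1.1 equiv), Et3N (1.5 equiv), CH2Cl2, −78 → 0 °C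
Reagents that add atoms: triisopropylsilyl trifluoromethanesulfonate, CC(C)[Si](C(C)C)(C(C)C)OS(=O)(=O)C(F)(F)F
Why: Soft enolisation of the ketone (silyl triflate/amine) can only occur toward C3 and, as with other alkyl vinyl ketones, should give mainly the Z silyl enol ether, which places the ester arm on the outside of the s-cis diene.

Step 5
Reactants: 2 2-methoxy-6-methyl-1,4-benzoquinone; 7 methyl (3Z)-4-[(triisopropylsilyl)oxy]hexa-3,5-dienoate
Product: 8 cis-fused endo adduct (5R,9R,10S): ring A 2-methoxy-2-ene-1,4-dione, 5α-H, 10α-CH3; ring B with C7=C8 triisopropylsilyl enol ether and 9β-CH2CO2Me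
Conditions: oxazaborolidine from (R)-α,α-diphenylprolinol and o-tolylboronic acid (20 mol %), Tf2NH (18 mol %), CH2Cl2, −78 → −20 °C
Reagents that add atoms: none
Why: The protonated oxazaborolidine binds the more basic vinylogous-ester carbonyl O4, which makes methyl-bearing C10 the electrophilic β-carbon, and the diene adds in a concerted, asynchronous endo [4+2] cycloaddition in which the C9–C10 bond leads; the closest known reaction type is the oxazaborolidinium-catalysed Diels–Alder reaction of unsymmetrical methyl- and methoxy-substituted benzoquinones with 2-silyloxy dienes. Ring B closes as a cyclohexene by this intermolecular [4+2] mode, both σ-bonds (C5–C6 and C9–C10) forming suprafacially on each partner and leaving the C7=C8 silyl enol ether as a masked C8 ketone. C10 is set by the catalyst, whose aryl group shields one face of the bound C5=C10 bond; C5 follows from suprafacial addition to the quinone double bond (5-H cis to the methyl), and C9 from the endo orientation together with the Z enol ether geometry (arm trans to the methyl). Site selectivity (C5=C10 rather than C2=C3) rests on deactivation of the methoxy-bearing double bond, and regioselectivity (C9 to C10) on the match between the silyloxy-activated diene terminus C9 and the β-carbon of the activated enone. C5 and C9 are both corrected later by equilibration, so only C10 has to be right here.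

Step 6
Reactants: 8 cis-fused endo adduct
Product: 10 cis-fused 1,4-diketone (C2 now CH2; 5α-H; 9β-CH2CO2Me; C7=C8 silyl enol ether), via methoxy diketone 9 (not isolated)
Conditions: SmI2 (5 equiv), THF/MeOH, −78 → 0 °C
Reagents that add atoms: none
Why: Samarium diiodide first reduces the ene-dione to the saturated diketone (two electron transfers and protonation) and then cleaves the C2–OMe bond α to the C1 ketone through the ketyl and β-elimination (reductive cleavage of an α-heterosubstituted ketone), while ester and silyl enol ether are inert and the C2 centre of 9 is only transient.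

Step 7
Reactants: 10 cis-fused 1,4-diketone
Product: 11 trans-fused 1,4-diketone (5β-H; otherwise as 10)
Conditions: NaOMe (0.2 equiv), MeOH/THF, 0 °C → rt
Reagents that add atoms: none
Why: Base-catalysed epimerisation α to the C4 ketone (enolate equilibration) should favour the trans-decalin, in which the axial C10 methyl faces sp2 C4 and C8 and so loses two syn-axial contacts, which sets C5 under thermodynamic control.

Step 8
Reactants: 11 trans-fused 1,4-diketone
Product: 12 1α,4ξ-diol (1α-OH equatorial and cis to the C10 methyl; C4 carbinol as a mixture; C7=C8 silyl enol ether and 9β-CH2CO2Me unchanged)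
Conditions: NaBH4 (3 equiv), MeOH/THF, 0 °C → rt
Reagents that add atoms: none
Why: Borohydride reduction of both ring A ketones, in which hydride should reach C1 anti to the axial methyl on the adjacent quaternary C10 (axial attack) to give the equatorial 1α-alcohol, whereas the C4 carbinol configuration does not matter because C4 is re-oxidised in step 11.

Step 9
Reactants: 12 1α,4ξ-diol
Product: 14 8-keto δ-lactone (O1–C12 lactone; 9α-arm; 4ξ-OH), via hydroxy keto ester 13 (not isolated)
Conditions: Bu4NF (1.2 equiv), THF, 0 °C → rt; then DBU (1.0 equiv), 40 °C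
Reagents that add atoms: none
Why: Fluoride desilylation unveils the C8 ketone (protonation at C7 leaves C9 untouched), after which DBU equilibrates C9 through the C8 enolate and only the 9α (equatorial) arm can reach O1 to close the all-chair δ-lactone (lactonisation with loss of methanol), so ring closure drains the equilibrium and sets C9 under thermodynamic control.

Step 10
Reactants: 14 8-keto δ-lactone
Product: 15 8(17)-methylene δ-lactone with 4ξ-OH
Conditions: CH2Br2, Zn, TiCl4, THF/CH2Cl2, 0 °C → rt
Reagents that add atoms: dibromomethane, BrCBr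
Why: Takai–Lombardo methylenation is a non-basic carbonyl olefination that works on hindered, enolisable ketones, leaves lactones alone and tolerates a free hydroxyl, and it creates no stereocentre.

Step 11
Reactants: 15 8(17)-methylene δ-lactone with 4ξ-OH
Product: 16 4-keto 8(17)-methylene δ-lactone
Conditions: Dess–Martin periodinane (1.3 equiv), CH2Cl2, rt
Reagents that add atoms: none
Why: Dess–Martin oxidation of the secondary alcohol regenerates the C4 ketone, now the only ketone in the molecule, and the adjacent C5 centre stays in the favoured trans arrangement.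

Step 12
Reactants: 16 4-keto 8(17)-methylene δ-lactone
Product: 17 4-(methoxymethylidene) 8(17)-methylene δ-lactone (E/Z mixture at the enol ether)
Conditions: [Ph3PCH2OMe]Cl (2.0 equiv), KOt-Bu (1.9 equiv), THF, 0 °C → rt
Reagents that add atoms: (methoxymethyl)triphenylphosphonium chloride, COC[P+](c1ccccc1)(c1ccccc1)c1ccccc1.[Cl-]
Why: Wittig methoxymethylenation of the single ketone (one-carbon homologation) should outpace attack on the δ-lactone at 0 °C, and the enol ether geometry is of no consequence because it is hydrolysed next.

Step 13
Reactants: 17 4-(methoxymethylidene) lactone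
Product: 18 4ξ-formyl 8(17)-methylene δ-lactone (C4 epimers)
Conditions: 2 M HCl, THF, rt
Reagents that add atoms: water, O
Why: Acid hydrolysis of the methyl enol ether (C-protonation, hemiacetal, loss of methanol) releases the aldehyde under conditions mild enough for the exocyclic methylene and the lactone, and the C4 configuration need not be controlled because C4 is enolised in the next step.

Step 14
Reactants: 18 4ξ-formyl lactone
Product: 20 4α-formyl-4β-methyl 8(17)-methylene δ-lactone, via potassium enolate 19 (not isolated)
Conditions: KOt-Bu (1.1 equiv), THF/t-BuOH, 0 °C; then MeI (5 equiv), 0 °C → rt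
Reagents that add atoms: iodomethane, CI
Why: α-Alkylation of an aldehyde enolate, in which tert-butoxide should deprotonate the aldehyde far more readily than the lactone and methyl iodide attacks the exocyclic enolate from the face opposite the syn-axial C10 methyl (equatorial attack), placing the new methyl equatorial (4β) and the formyl group axial (4α, cis to the C10 methyl).

Step 15
Reactants: 20 4α-formyl-4β-methyl lactone
Product: 21 4α-carboxylic acid (8(17)-methylene δ-lactone)
Conditions: NaClO2, NaH2PO4, 2-methyl-2-butene, t-BuOH/H2O, rt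
Reagents that add atoms: sodium chlorite, [Na+].[O-]Cl=O
Why: Pinnick oxidation converts the hindered aldehyde into the acid without touching the quaternary centre, the alkene scavenger intercepting HOCl before it can add to the exocyclic methylene.

Step 16
Reactants: 21 4α-carboxylic acid
Product: 22 methyl ester lactone (4α-CO2Me, 4β-CH3, 8(17)-methylene, O1–C12 δ-lactone)
Conditions: MeI, K2CO3, DMF, rt
Reagents that add atoms: iodomethane, CI
Why: SN2 O-alkylation of the carboxylate avoids nucleophilic addition at the hindered axial carboxyl carbon and leaves the lactone intact.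

Step 17
Reactants: 22 methyl ester lactone
Product: 23 lactol (C12 hemiacetal, anomeric mixture)
Conditions: i-Bu2AlH (1.2 equiv), CH2Cl2, −78 °C
Reagents that add atoms: none
Why: Partial reduction of a lactone to the lactol with i-Bu2AlH at −78 °C (stable aluminium hemiacetal) should be selective because the axial methyl ester on quaternary C4 is far more hindered, and the anomeric centre is not retained.

Step 18
Reactants: 23 lactol
Product: 24 hydroxy enal (1α-OH; side chain CH2–CH=C(CH3)–CHO with 12E geometry)
Conditions: Ph3P=C(CH3)CHO (3 equiv), toluene, 100 °C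
Reagents that add atoms: 2-(triphenylphosphoranylidene)propanal, CC(C=O)=P(c1ccccc1)(c1ccccc1)c1ccccc1
Why: Wittig olefination of the lactol through its open hydroxy-aldehyde form with a formyl-stabilised ylide, which gives the trisubstituted enal with E geometry (CHO trans to the chain), under neutral conditions that disfavour re-addition of the C1 hydroxyl.

Step 19
Reactants: 24 hydroxy enal
Product: 25 acetoxy enal (1α-OAc)
Conditions: Ac2O, DMAP (0.2 equiv), pyridine, CH2Cl2, 0 °C → rt
Reagents that add atoms: acetic anhydride, CC(=O)OC(C)=O
Why: DMAP-catalysed acylation esterifies the hindered equatorial C1 hydroxyl without change at C1.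

Step 20
Reactants: 25 acetoxy enal
Product: 26 target, methyl (1S,4R,5S,9R,10S)-1-acetoxylabda-8(17),12E,14-trien-19-oate (descriptors as drawn in the SMILES)
Conditions: [Ph3PCH3]Br (1.3 equiv), NaN(SiMe3)2 (1.2 equiv), THF, −78 → 0 °C
Reagents that add atoms: methyltriphenylphosphonium bromide, C[P+](c1ccccc1)(c1ccccc1)c1ccccc1.[Br-]
Why: Wittig methylenation adds to the aldehyde carbonyl of the enal (1,2-olefination) much faster than to the acetate or the hindered methyl ester at low temperature and leaves the C12=C13 geometry untouched, which completes the (12E)-diene.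

**Compound list**

1 | 2-methoxy-6-methylphenol | Cc1cccc(OC)c1O | starting material
2 | 2-methoxy-6-methyl-1,4-benzoquinone | COC1=CC(=O)C=C(C)C1=O | intermediate
3 | methyl 4-chloro-4-oxobutanoate | COC(=O)CCC(=O)Cl | starting material
4 | methyl 4-[methoxy(methyl)amino]-4-oxobutanoate | COC(=O)CCC(=O)N(C)OC | intermediate
5 | vinylmagnesium bromide | C=C[Mg]Br | starting material
6 | methyl 4-oxohex-5-enoate | C=CC(=O)CCC(=O)OC | intermediate
7 | methyl (3Z)-4-[(triisopropylsilyl)oxy]hexa-3,5-dienoate | C=C/C(O[Si](C(C)C)(C(C)C)C(C)C)=C/CC(=O)OC | intermediate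
8 | cis-fused endo adduct (5R,9R,10S): 2-methoxy-2-ene-1,4-dione ring A, 5α-H, 10α-CH3, C7=C8 silyl enol ether, 9β-CH2CO2Me | COC(=O)C[C@H]1C(O[Si](C(C)C)(C(C)C)C(C)C)=CC[C@@H]2[C@@]1(C)C(=O)C(OC)=CC2=O | intermediate
9 | 2-methoxy-1,4-diketone (C2=C3 of 8 reduced; C2 epimers) | COC(=O)C[C@H]1C(O[Si](C(C)C)(C(C)C)C(C)C)=CC[C@@H]2[C@@]1(C)C(=O)C(OC)CC2=O | intermediate (not isolated)
10 | cis-fused 1,4-diketone (5α-H) | COC(=O)C[C@H]1C(O[Si](C(C)C)(C(C)C)C(C)C)=CC[C@@H]2[C@@]1(C)C(=O)CCC2=O | intermediate
11 | trans-fused 1,4-diketone (5β-H) | COC(=O)C[C@H]1C(O[Si](C(C)C)(C(C)C)C(C)C)=CC[C@H]2[C@@]1(C)C(=O)CCC2=O | intermediate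
12 | 1α,4ξ-diol with C7=C8 silyl enol ether and 9β-CH2CO2Me | COC(=O)C[C@H]1C(O[Si](C(C)C)(C(C)C)C(C)C)=CC[C@H]2[C@@]1(C)[C@@H](O)CCC2O | intermediate
13 | 8-keto 1α,4ξ-diol methyl ester (9β-arm) | COC(=O)C[C@H]1C(=O)CC[C@H]2[C@@]1(C)[C@@H](O)CCC2O | intermediate (not isolated)
14 | 8-keto O1–C12 δ-lactone, 9α-arm, 4ξ-OH | O=C1C[C@@H]2C(=O)CC[C@H]3[C@@]2(C)[C@@H](O1)CCC3O | intermediate
15 | 8(17)-methylene δ-lactone, 4ξ-OH | O=C1C[C@@H]2C(=C)CC[C@H]3[C@@]2(C)[C@@H](O1)CCC3O | intermediate
16 | 4-keto 8(17)-methylene δ-lactone | O=C1C[C@@H]2C(=C)CC[C@H]3[C@@]2(C)[C@@H](O1)CCC3=O | intermediate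
17 | 4-(methoxymethylidene) 8(17)-methylene δ-lactone (E/Z) | O=C1C[C@@H]2C(=C)CC[C@H]3[C@@]2(C)[C@@H](O1)CCC3=COC | intermediate
18 | 4ξ-formyl 8(17)-methylene δ-lactone | O=C1C[C@@H]2C(=C)CC[C@H]3[C@@]2(C)[C@@H](O1)CCC3C=O | intermediate
19 | potassium enolate of 18 | O=C1C[C@@H]2C(=C)CC[C@H]3[C@@]2(C)[C@@H](O1)CCC3=C[O-].[K+] | intermediate (not isolated)
20 | 4α-formyl-4β-methyl 8(17)-methylene δ-lactone | O=C1C[C@@H]2C(=C)CC[C@H]3[C@@]2(C)[C@@H](O1)CC[C@@]3(C)C=O | intermediate
21 | 4α-carboxylic acid of the δ-lactone | O=C1C[C@@H]2C(=C)CC[C@H]3[C@@]2(C)[C@@H](O1)CC[C@@]3(C)C(=O)O | intermediate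
22 | 4α-methyl ester of the δ-lactone | O=C1C[C@@H]2C(=C)CC[C@H]3[C@@]2(C)[C@@H](O1)CC[C@@]3(C)C(=O)OC | intermediate
23 | lactol (C12 hemiacetal, anomers) | OC1C[C@@H]2C(=C)CC[C@H]3[C@@]2(C)[C@@H](O1)CC[C@@]3(C)C(=O)OC | intermediate
24 | 1α-hydroxy (12E)-enal | O=C/C(C)=C/C[C@@H]1C(=C)CC[C@H]2[C@@]1(C)[C@@H](O)CC[C@@]2(C)C(=O)OC | intermediate
25 | 1α-acetoxy (12E)-enal | O=C/C(C)=C/C[C@@H]1C(=C)CC[C@H]2[C@@]1(C)[C@@H](OC(C)=O)CC[C@@]2(C)C(=O)OC | intermediate
26 | methyl (1S,4R,5S,9R,10S)-1-acetoxylabda-8(17),12E,14-trien-19-oate | C=C/C(C)=C/C[C@@H]1C(=C)CC[C@H]2[C@@]1(C)[C@@H](OC(C)=O)CC[C@@]2(C)C(=O)OC | target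

**Step count and weak points**

Total: 20 steps. Longest linear sequence: 19 steps (steps 2–4, then 5–20, from methyl 4-chloro-4-oxobutanoate).

Step 5 (cycloaddition). What may go wrong: the catalyst may discriminate poorly between the two faces of C5=C10 for this hindered pair, or be slowed by the ester and silyl ether donors, so that the adduct is formed with low enantiomeric purity. Fallback: starting from 2 and 7, the cycloaddition is promoted by BF3·OEt2 in CH2Cl2 at −78 °C, which binds the same vinylogous-ester carbonyl and should give the same regio- and endo-isomer as the racemic adduct F1. The enantiomers are then separated by preparative chromatography on a chiral stationary phase (amylose carbamate, supercritical CO2/alcohol). The route is rejoined at 8.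

Step 18 (lactol olefination). What may go wrong: the all-chair lactol may stay closed, so that the weakly nucleophilic formyl ylide reacts slowly, and the liberated C1 hydroxyl may add back to the new enal (oxa-Michael ring closure). Fallback: starting from 23, NaBH4 in MeOH should reduce the open form to the 1α,12-diol F2. t-BuMe2SiCl/imidazole silylates only the primary hydroxyl to give the 12-silyl ether F3. Ac2O/DMAP then gives the 1α-acetate F4, and HF·pyridine frees the 1α-acetoxy-12-ol F5. Dess–Martin oxidation gives the acetoxy aldehyde F6, a free aldehyde that should react normally with Ph3P=C(CH3)CHO in toluene. The route is rejoined at 25.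

Step 6 (double reduction in one flask). What may go wrong: C2–O cleavage may stop short, or the diketone may be reduced further, when both samarium reductions are run together. Fallback: starting from 8, Zn dust in AcOH reduces only the ene-dione and 9 is isolated. DBU in CH2Cl2 then removes methanol by E1cB elimination (the C2 methoxy group is β to the C4 carbonyl) to give the methoxy-free ene-dione F7. A second Zn/AcOH reduction gives the diketone. The route is rejoined at 10, and step 7 converges any trans isomer already present.

Further compounds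
F1 | step 5 | racemic adduct (8 together with its mirror image) | COC(=O)C[C@H]1C(O[Si](C(C)C)(C(C)C)C(C)C)=CC[C@@H]2[C@@]1(C)C(=O)C(OC)=CC2=O.COC(=O)C[C@@H]1C(O[Si](C(C)C)(C(C)C)C(C)C)=CC[C@H]2[C@]1(C)C(=O)C(OC)=CC2=O
F2 | step 18 | 1α,12-diol (4α-CO2Me, 8(17)-methylene) | OCC[C@@H]1C(=C)CC[C@H]2[C@@]1(C)[C@@H](O)CC[C@@]2(C)C(=O)OC
F3 | step 18 | 12-O-tert-butyldimethylsilyl ether of F2 | CC(C)(C)[Si](C)(C)OCC[C@@H]1C(=C)CC[C@H]2[C@@]1(C)[C@@H](O)CC[C@@]2(C)C(=O)OC
F4 | step 18 | 1α-acetate of F3 | CC(C)(C)[Si](C)(C)OCC[C@@H]1C(=C)CC[C@H]2[C@@]1(C)[C@@H](OC(C)=O)CC[C@@]2(C)C(=O)OC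
F5 | step 18 | 1α-acetoxy-12-ol | OCC[C@@H]1C(=C)CC[C@H]2[C@@]1(C)[C@@H](OC(C)=O)CC[C@@]2(C)C(=O)OC
F6 | step 18 | 1α-acetoxy-12-al | O=CC[C@@H]1C(=C)CC[C@H]2[C@@]1(C)[C@@H](OC(C)=O)CC[C@@]2(C)C(=O)OC
F7 | step 6 | methoxy-free 2-ene-1,4-dione (C5 epimers) | COC(=O)C[C@H]1C(O[Si](C(C)C)(C(C)C)C(C)C)=CCC2[C@@]1(C)C(=O)C=CC2=O
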